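## Retrosynthetic overview

- The ester between the two halves is made last, by acylating the primary hydroxyl of a lactone diol with a silyl-protected acrylic acid; a Pinnick oxidation and desilylation then finish the target.
- Both halves come from the two enantiomers of 4-isopropylcyclohex-2-enone (organocatalytic Michael addition of 3-methylbutanal to methyl vinyl ketone, then aldol condensation).
- Each enone receives the same C4 alkenyl Grignard reagent (made once from TRIS) by copper-catalysed trans 1,4-addition with enolate triflation, followed by palladium-catalysed hydroxymethylation of the enol triflate.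
- Lactone half: the seven-membered lactone is closed onto the finished cyclohexene by a palladium-catalysed transpositional carbonylative lactonization of an allylic carbonate; OsO4 then sets the tertiary carbinol.
- Acid half: E-selective oxidation of the 2-alkylidene-1,3-diol. Ring order: cyclohexene rings first, lactone ring second, union last.

Assumption: the bicyclic half is numbered as a 2-benzoxepine (C1 lactone carbonyl, O2, C3, C4, C5, C5a, C6–C9, C9a), and catalysts, ligands and reagents are purchased.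

## Route

Step 1
Reactants: 1 2-amino-2-(hydroxymethyl)propane-1,3-diol (TRIS)
Product: 2 (5-amino-2,2-dimethyl-1,3-dioxan-5-yl)methanol
Conditions: 2,2-dimethoxypropane, TsOH·H2O (1.05 equiv), DMF, rt; then Et3N
Reagents that add atoms: 2,2-dimethoxypropane, COC(C)(C)OC
Why: Acid-catalysed transacetalization (acetonide formation) ties two hydroxyls of the ammonium triol into a 1,3-dioxane and leaves the 1,2-amino alcohol needed for the next cleavage.

Step 2
Reactants: 2 (5-amino-2,2-dimethyl-1,3-dioxan-5-yl)methanol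
Product: 3 2,2-dimethyl-1,3-dioxan-5-one
Conditions: NaIO4, KH2PO4, H2O, 0 °C → rt
Reagents that add atoms: water, O
Why: Periodate cleavage of the 1,2-amino alcohol (Malaprade-type) removes the CH2OH carbon as formaldehyde, and hydrolysis of the resulting imine leaves the ketone.

Step 3
Reactants: 3 2,2-dimethyl-1,3-dioxan-5-one
Product: 4 5-(bromomethylidene)-2,2-dimethyl-1,3-dioxane
Conditions: BrCH2PPh3Br, KOtBu, THF, −78 °C → rt
Reagents that add atoms: (bromomethyl)triphenylphosphonium bromide, BrC[P+](c1ccccc1)(c1ccccc1)c1ccccc1.[Br-]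
Why: Wittig bromomethylenation with Ph3P=CHBr; the ketone is symmetric, so no alkene geometry arises.

Step 4
Reactants: 5 3-methylbutanal; 6 but-3-en-2-one
Product: 7 (2S)-5-oxo-2-(propan-2-yl)hexanal
Conditions: (S)-2-[methoxy(diphenyl)methyl]pyrrolidine (5 mol %), ethyl 3,4-dihydroxybenzoate (20 mol %), neat, 4 °C
Reagents that add atoms: none
Why: Enamine-catalysed asymmetric Michael addition; the diphenyl(methoxy)methyl group shields one face of the E-enamine, so the enone adds to the other face and gives the 2S aldehyde.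

Step 5
Reactants: 7 (2S)-5-oxo-2-(propan-2-yl)hexanal
Product: 9 (4S)-4-(propan-2-yl)cyclohex-2-en-1-one, via aldol adduct 8 (not isolated)
Conditions: LiOH (0.1 equiv), i-PrOH, rt
Reagents that add atoms: none
Why: Intramolecular aldol condensation (second stage of a Robinson annulation) of the methyl ketone onto the aldehyde, then dehydration; the mild base leaves the C4 stereocentre intact.

Step 6
Reactants: 4 5-(bromomethylidene)-2,2-dimethyl-1,3-dioxane
Product: 10 bromo[(2,2-dimethyl-1,3-dioxan-5-ylidene)methyl]magnesium (alkenylmagnesium bromide, titrated THF solution)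
Conditions: Mg turnings, THF, 50 °C; titrated and stored under argon, one batch divided between steps 7 and 16
Reagents that add atoms: magnesium, [Mg]
Why: Grignard reagent formation by insertion of magnesium into the alkenyl C–Br bond; the acetal oxygens sit on the allylic carbons and not β to the metal, so the reagent does not eliminate and keeps as a stock solution.

Step 7
Reactants: 9 (4S)-4-(propan-2-yl)cyclohex-2-en-1-one; 10 bromo[(2,2-dimethyl-1,3-dioxan-5-ylidene)methyl]magnesium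
Product: 12 (3R,4S)-3-[(2,2-dimethyl-1,3-dioxan-5-ylidene)methyl]-4-(propan-2-yl)cyclohex-1-en-1-yl trifluoromethanesulfonate, via magnesium enolate 11 (not isolated)
Conditions: 10 (1.3 equiv), CuBr·SMe2 (10 mol %), THF, −78 → −40 °C; then Comins' reagent, −78 °C → rt
Reagents that add atoms: Comins' reagent (N-(5-chloropyridin-2-yl)-1,1,1-trifluoro-N-(trifluoromethanesulfonyl)methanesulfonamide), FC(F)(F)S(=O)(=O)N(c1ccc(Cl)cn1)S(=O)(=O)C(F)(F)F
Why: Copper-catalysed conjugate addition of the alkenyl Grignard reagent takes place anti to the C4 isopropyl group (axial attack on the half-chair), which sets the 3,4-trans centre, and the regiodefined magnesium enolate is trapped on oxygen as the enol triflate.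

Step 8
Reactants: 12 (3R,4S)-3-[(2,2-dimethyl-1,3-dioxan-5-ylidene)methyl]-4-(propan-2-yl)cyclohex-1-en-1-yl trifluoromethanesulfonate
Product: 13 [(3S,4S)-3-[(2,2-dimethyl-1,3-dioxan-5-ylidene)methyl]-4-(propan-2-yl)cyclohex-1-en-1-yl]methanol
Conditions: Bu3SnCH2OH, Pd(PPh3)4 (5 mol %), LiCl, 1,4-dioxane, 90 °C
Reagents that add atoms: (tributylstannyl)methanol, OC[Sn](CCCC)(CCCC)CCCC
Why: Stille cross-coupling of the enol triflate transfers the hydroxymethyl group from tin with retention of the alkene position; no stereocentre is touched.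

Step 9
Reactants: 13 [(3S,4S)-3-[(2,2-dimethyl-1,3-dioxan-5-ylidene)methyl]-4-(propan-2-yl)cyclohex-1-en-1-yl]methanol
Product: 14 tert-butyl{[(3S,4S)-3-[(2,2-dimethyl-1,3-dioxan-5-ylidene)methyl]-4-(propan-2-yl)cyclohex-1-en-1-yl]methoxy}diphenylsilane
Conditions: TBDPSCl, imidazole, CH2Cl2, 0 °C → rt
Reagents that add atoms: tert-butyl(chloro)diphenylsilane, CC(C)(C)[Si](Cl)(c1ccccc1)c1ccccc1
Why: Silylation of the primary allylic alcohol with an acid-stable silyl group that survives the acetonide removal and the later oxidations.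

Step 10
Reactants: 14 tert-butyl{[(3S,4S)-3-[(2,2-dimethyl-1,3-dioxan-5-ylidene)methyl]-4-(propan-2-yl)cyclohex-1-en-1-yl]methoxy}diphenylsilane
Product: 15 2-{[(1S,6S)-3-({[tert-butyl(diphenyl)silyl]oxy}methyl)-6-(propan-2-yl)cyclohex-2-en-1-yl]methylidene}propane-1,3-diol
Conditions: PPTS (10 mol %), MeOH, rt
Reagents that add atoms: none
Why: Acid-catalysed transacetalization to methanol releases the 1,3-diol while the TBDPS ether stays.

Step 11
Reactants: 15 2-{[(1S,6S)-3-({[tert-butyl(diphenyl)silyl]oxy}methyl)-6-(propan-2-yl)cyclohex-2-en-1-yl]methylidene}propane-1,3-diol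
Product: 16 (2E)-3-[(1S,6S)-3-({[tert-butyl(diphenyl)silyl]oxy}methyl)-6-(propan-2-yl)cyclohex-2-en-1-yl]-2-(hydroxymethyl)prop-2-enal
Conditions: MnO2 (10 equiv), CH2Cl2, 0 °C, stopped at mono-oxidation
Reagents that add atoms: none
Why: Chemoselective allylic oxidation; the CH2OH trans to the ring (cis to the vinylic H) is the accessible one, the other being screened by the branched ring carbon through allylic 1,3-strain and deactivated once the enal has formed, so the 2E aldehyde results.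

Step 12
Reactants: 16 (2E)-3-[(1S,6S)-3-({[tert-butyl(diphenyl)silyl]oxy}methyl)-6-(propan-2-yl)cyclohex-2-en-1-yl]-2-(hydroxymethyl)prop-2-enal
Product: 17 (2E)-2-({[tert-butyl(dimethyl)silyl]oxy}methyl)-3-[(1S,6S)-3-({[tert-butyl(diphenyl)silyl]oxy}methyl)-6-(propan-2-yl)cyclohex-2-en-1-yl]prop-2-enal
Conditions: TBSCl, imidazole, CH2Cl2, 0 °C
Reagents that add atoms: tert-butyl(chloro)dimethylsilane, CC(C)(C)[Si](C)(C)Cl
Why: Silylation of the remaining primary hydroxyl so that the acid cannot acylate itself in the coupling.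

Step 13
Reactants: 17 (2E)-2-({[tert-butyl(dimethyl)silyl]oxy}methyl)-3-[(1S,6S)-3-({[tert-butyl(diphenyl)silyl]oxy}methyl)-6-(propan-2-yl)cyclohex-2-en-1-yl]prop-2-enal
Product: 18 (2E)-2-({[tert-butyl(dimethyl)silyl]oxy}methyl)-3-[(1S,6S)-3-({[tert-butyl(diphenyl)silyl]oxy}methyl)-6-(propan-2-yl)cyclohex-2-en-1-yl]prop-2-enoic acid
Conditions: NaClO2, NaH2PO4, 2-methylbut-2-ene, t-BuOH/H2O, 0 °C → rt
Reagents that add atoms: sodium chlorite, [Na+].[O-]Cl=O
Why: Pinnick oxidation converts the enal to the acid without touching the alkene geometry, the skipped diene or the silyl ethers.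

Step 14
Reactants: 5 3-methylbutanal; 6 but-3-en-2-one
Product: 19 (2R)-5-oxo-2-(propan-2-yl)hexanal
Conditions: (R)-2-[methoxy(diphenyl)methyl]pyrrolidine (5 mol %), ethyl 3,4-dihydroxybenzoate (20 mol %), neat, 4 °C
Reagents that add atoms: none
Why: The same enamine-catalysed Michael addition as step 4 with the enantiomeric catalyst gives the 2R aldehyde.

Step 15
Reactants: 19 (2R)-5-oxo-2-(propan-2-yl)hexanal
Product: 21 (4R)-4-(propan-2-yl)cyclohex-2-en-1-one, via aldol adduct 20 (not isolated)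
Conditions: LiOH (0.1 equiv), i-PrOH, rt
Reagents that add atoms: none
Why: Intramolecular aldol condensation as in step 5, in the mirror-image series.

Step 16
Reactants: 21 (4R)-4-(propan-2-yl)cyclohex-2-en-1-one; 10 bromo[(2,2-dimethyl-1,3-dioxan-5-ylidene)methyl]magnesium
Product: 23 (3S,4R)-3-[(2,2-dimethyl-1,3-dioxan-5-ylidene)methyl]-4-(propan-2-yl)cyclohex-1-en-1-yl trifluoromethanesulfonate, via magnesium enolate 22 (not isolated)
Conditions: 10 (1.3 equiv), CuBr·SMe2 (10 mol %), THF, −78 → −40 °C; then Comins' reagent, −78 °C → rt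
Reagents that add atoms: Comins' reagent (N-(5-chloropyridin-2-yl)-1,1,1-trifluoro-N-(trifluoromethanesulfonyl)methanesulfonamide), FC(F)(F)S(=O)(=O)N(c1ccc(Cl)cn1)S(=O)(=O)C(F)(F)F
Why: Copper-catalysed conjugate addition anti to the isopropyl group sets the trans centre, and the magnesium enolate is trapped as the enol triflate, as in step 7.

Step 17
Reactants: 23 (3S,4R)-3-[(2,2-dimethyl-1,3-dioxan-5-ylidene)methyl]-4-(propan-2-yl)cyclohex-1-en-1-yl trifluoromethanesulfonate
Product: 24 [(3R,4R)-3-[(2,2-dimethyl-1,3-dioxan-5-ylidene)methyl]-4-(propan-2-yl)cyclohex-1-en-1-yl]methanol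
Conditions: Bu3SnCH2OH, Pd(PPh3)4 (5 mol %), LiCl, 1,4-dioxane, 90 °C
Reagents that add atoms: (tributylstannyl)methanol, OC[Sn](CCCC)(CCCC)CCCC
Why: Stille hydroxymethylation of the enol triflate, as in step 8.

Step 18
Reactants: 24 [(3R,4R)-3-[(2,2-dimethyl-1,3-dioxan-5-ylidene)methyl]-4-(propan-2-yl)cyclohex-1-en-1-yl]methanol
Product: 25 tert-butyl {[(3R,4R)-3-[(2,2-dimethyl-1,3-dioxan-5-ylidene)methyl]-4-(propan-2-yl)cyclohex-1-en-1-yl]methyl} carbonate
Conditions: Boc2O, DMAP (10 mol %), CH2Cl2, 0 °C → rt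
Reagents that add atoms: di-tert-butyl dicarbonate, CC(C)(C)OC(=O)OC(=O)OC(C)(C)C
Why: DMAP-catalysed O-acylation turns the allylic alcohol into an allylic carbonate whose ionization later releases only CO2 and the poorly nucleophilic tert-butoxide.

Step 19
Reactants: 25 tert-butyl {[(3R,4R)-3-[(2,2-dimethyl-1,3-dioxan-5-ylidene)methyl]-4-(propan-2-yl)cyclohex-1-en-1-yl]methyl} carbonate
Product: 26 tert-butyl {[(3R,4R)-3-[3-hydroxy-2-(hydroxymethyl)prop-1-en-1-yl]-4-(propan-2-yl)cyclohex-1-en-1-yl]methyl} carbonate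
Conditions: PPTS (10 mol %), MeOH, rt
Reagents that add atoms: none
Why: Acid-catalysed transacetalization frees the side-chain diol; the tert-butyl carbonate tolerates the weak acid.

Step 20
Reactants: 26 tert-butyl {[(3R,4R)-3-[3-hydroxy-2-(hydroxymethyl)prop-1-en-1-yl]-4-(propan-2-yl)cyclohex-1-en-1-yl]methyl} carbonate
Product: 27 (5aS,6R,9aS)-4-(hydroxymethyl)-9-methylidene-6-(propan-2-yl)-5a,6,7,8,9,9a-hexahydro-2-benzoxepin-1(3H)-one
Conditions: Pd2(dba)3 (2.5 mol %), Xantphos (6 mol %), CO (20 bar), THF (0.005 M), 50 °C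
Reagents that add atoms: carbon monoxide, [C-]#[O+]
Why: Proposed new method: zerovalent palladium ionizes the allylic carbonate (loss of CO2 and tert-butoxide) to an η3-allyl complex spanning the exocyclic CH2 and the ring carbon; tert-butoxide deprotonates the (Z)-CH2OH, whose alkoxide binds palladium and takes up CO to give a tethered alkoxycarbonyl(allyl)palladium species; the tether reaches only the ring terminus, so C–C reductive elimination there closes the seven-membered lactone with transposition of the alkene to the exocyclic position, while carbonylation at the CH2 terminus is reversible and has no intramolecular trap; the diequatorial, trans-fused closure is expected to give 9aS; the closest known reaction type is the Tsuji decarboxylative carbonylation of allylic carbonates to β,γ-unsaturated esters, together with palladium-catalysed cyclocarbonylation of unsaturated alcohols, neither shown for seven-membered lactone closure at the more substituted allyl terminus.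

Step 21
Reactants: 27 (5aS,6R,9aS)-4-(hydroxymethyl)-9-methylidene-6-(propan-2-yl)-5a,6,7,8,9,9a-hexahydro-2-benzoxepin-1(3H)-one
Product: 28 (5aS,6R,9aS)-9-methylidene-1-oxo-6-(propan-2-yl)-1,3,5a,6,7,8,9,9a-octahydro-2-benzoxepine-4-carbaldehyde
Conditions: MnO2, CH2Cl2, rt
Reagents that add atoms: none
Why: Neutral allylic oxidation with MnO2 gives the enal, which also deactivates the ring alkene before the dihydroxylation; the β,γ-unsaturated lactone is not isomerized under these conditions.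

Step 22
Reactants: 28 (5aS,6R,9aS)-9-methylidene-1-oxo-6-(propan-2-yl)-1,3,5a,6,7,8,9,9a-octahydro-2-benzoxepine-4-carbaldehyde
Product: 29 (5aS,6R,9S,9aS)-9-hydroxy-9-(hydroxymethyl)-1-oxo-6-(propan-2-yl)-1,3,5a,6,7,8,9,9a-octahydro-2-benzoxepine-4-carbaldehyde
Conditions: OsO4 (2 mol %), NMO, acetone/H2O (9:1), 0 °C; crude product used at once
Reagents that add atoms: N-methylmorpholine N-oxide, C[N+]1([O-])CCOCC1; water, O
Why: Upjohn dihydroxylation; OsO4 ignores the electron-poor enal alkene and adds to the exocyclic 1,1-disubstituted alkene from the equatorial face of the chair, which places the tertiary OH equatorial and the CH2OH axial, cis to the lactone carbonyl carbon (9S).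

Step 23
Reactants: 29 (5aS,6R,9S,9aS)-9-hydroxy-9-(hydroxymethyl)-1-oxo-6-(propan-2-yl)-1,3,5a,6,7,8,9,9a-octahydro-2-benzoxepine-4-carbaldehyde; 18 (2E)-2-({[tert-butyl(dimethyl)silyl]oxy}methyl)-3-[(1S,6S)-3-({[tert-butyl(diphenyl)silyl]oxy}methyl)-6-(propan-2-yl)cyclohex-2-en-1-yl]prop-2-enoic acid
Product: 30 {(5aS,6R,9S,9aS)-4-formyl-9-hydroxy-1-oxo-6-(propan-2-yl)-1,3,5a,6,7,8,9,9a-octahydro-2-benzoxepin-9-yl}methyl (2E)-2-({[tert-butyl(dimethyl)silyl]oxy}methyl)-3-[(1S,6S)-3-({[tert-butyl(diphenyl)silyl]oxy}methyl)-6-(propan-2-yl)cyclohex-2-en-1-yl]prop-2-enoate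
Conditions: DCC, DMAP (10 mol %), CH2Cl2, −10 °C → rt
Reagents that add atoms: none
Why: Steglich esterification acylates only the primary hydroxyl of the primary/tertiary 1,2-diol; it is run cold on fresh 29 so that acylation outruns attack of that hydroxyl on the lactone carbonyl.

Step 24
Reactants: 30 {(5aS,6R,9S,9aS)-4-formyl-9-hydroxy-1-oxo-6-(propan-2-yl)-1,3,5a,6,7,8,9,9a-octahydro-2-benzoxepin-9-yl}methyl (2E)-2-({[tert-butyl(dimethyl)silyl]oxy}methyl)-3-[(1S,6S)-3-({[tert-butyl(diphenyl)silyl]oxy}methyl)-6-(propan-2-yl)cyclohex-2-en-1-yl]prop-2-enoate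
Product: 31 (5aS,6R,9S,9aS)-9-({[(2E)-2-({[tert-butyl(dimethyl)silyl]oxy}methyl)-3-[(1S,6S)-3-({[tert-butyl(diphenyl)silyl]oxy}methyl)-6-(propan-2-yl)cyclohex-2-en-1-yl]prop-2-enoyl]oxy}methyl)-9-hydroxy-1-oxo-6-(propan-2-yl)-1,3,5a,6,7,8,9,9a-octahydro-2-benzoxepine-4-carboxylic acid
Conditions: NaClO2, NaH2PO4, 2-methylbut-2-ene, t-BuOH/H2O, 0 °C → rt
Reagents that add atoms: sodium chlorite, [Na+].[O-]Cl=O
Why: Pinnick oxidation of the enal gives the ring carboxylic acid under buffered conditions that leave the esters, silyl ethers and alkenes alone.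

Step 25
Reactants: 31 (5aS,6R,9S,9aS)-9-({[(2E)-2-({[tert-butyl(dimethyl)silyl]oxy}methyl)-3-[(1S,6S)-3-({[tert-butyl(diphenyl)silyl]oxy}methyl)-6-(propan-2-yl)cyclohex-2-en-1-yl]prop-2-enoyl]oxy}methyl)-9-hydroxy-1-oxo-6-(propan-2-yl)-1,3,5a,6,7,8,9,9a-octahydro-2-benzoxepine-4-carboxylic acid
Product: 32 (5aS,6R,9S,9aS)-9-hydroxy-9-({[(2E)-2-(hydroxymethyl)-3-[(1S,6S)-3-(hydroxymethyl)-6-(propan-2-yl)cyclohex-2-en-1-yl]prop-2-enoyl]oxy}methyl)-1-oxo-6-(propan-2-yl)-1,3,5a,6,7,8,9,9a-octahydro-2-benzoxepine-4-carboxylic acid (CNP0361406.8)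
Conditions: HF·pyridine, pyridine, THF, 0 °C → rt
Reagents that add atoms: none
Why: Fluoride-mediated desilylation removes both silyl ethers under mildly acidic conditions that spare the ester, the β-hydroxy lactone and the skipped diene.

## Compound list

1 | 2-amino-2-(hydroxymethyl)propane-1,3-diol (TRIS) | NC(CO)(CO)CO | starting material
2 | (5-amino-2,2-dimethyl-1,3-dioxan-5-yl)methanol | CC1(C)OCC(N)(CO)CO1 | intermediate
3 | 2,2-dimethyl-1,3-dioxan-5-one | CC1(C)OCC(=O)CO1 | intermediate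
4 | 5-(bromomethylidene)-2,2-dimethyl-1,3-dioxane | CC1(C)OCC(=CBr)CO1 | intermediate
5 | 3-methylbutanal | CC(C)CC=O | starting material
6 | but-3-en-2-one (methyl vinyl ketone) | CC(=O)C=C | starting material
7 | (2S)-5-oxo-2-(propan-2-yl)hexanal | CC(C)[C@@H](C=O)CCC(C)=O | intermediate
8 | aldol adduct: (4S)-3-hydroxy-4-(propan-2-yl)cyclohexan-1-one, both C3 epimers | CC(C)[C@@H]1CCC(=O)CC1O | intermediate
9 | (4S)-4-(propan-2-yl)cyclohex-2-en-1-one ((S)-cryptone) | CC(C)[C@@H]1CCC(=O)C=C1 | intermediate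
10 | bromo[(2,2-dimethyl-1,3-dioxan-5-ylidene)methyl]magnesium (alkenylmagnesium bromide, titrated THF solution) | CC1(C)OCC(=C[Mg]Br)CO1 | intermediate
11 | magnesium enolate: bromomagnesium (3R,4S)-3-[(2,2-dimethyl-1,3-dioxan-5-ylidene)methyl]-4-(propan-2-yl)cyclohex-1-en-1-olate | CC1(C)OCC(=C[C@@H]2C=C(O[Mg]Br)CC[C@H]2C(C)C)CO1 | intermediate
12 | (3R,4S)-3-[(2,2-dimethyl-1,3-dioxan-5-ylidene)methyl]-4-(propan-2-yl)cyclohex-1-en-1-yl trifluoromethanesulfonate (3,4-trans) | CC1(C)OCC(=C[C@@H]2C=C(OS(=O)(=O)C(F)(F)F)CC[C@H]2C(C)C)CO1 | intermediate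
13 | [(3S,4S)-3-[(2,2-dimethyl-1,3-dioxan-5-ylidene)methyl]-4-(propan-2-yl)cyclohex-1-en-1-yl]methanol | CC1(C)OCC(=C[C@@H]2C=C(CO)CC[C@H]2C(C)C)CO1 | intermediate
14 | tert-butyl{[(3S,4S)-3-[(2,2-dimethyl-1,3-dioxan-5-ylidene)methyl]-4-(propan-2-yl)cyclohex-1-en-1-yl]methoxy}diphenylsilane | CC1(C)OCC(=C[C@@H]2C=C(CO[Si](c3ccccc3)(c3ccccc3)C(C)(C)C)CC[C@H]2C(C)C)CO1 | intermediate
15 | 2-{[(1S,6S)-3-({[tert-butyl(diphenyl)silyl]oxy}methyl)-6-(propan-2-yl)cyclohex-2-en-1-yl]methylidene}propane-1,3-diol | OCC(CO)=C[C@@H]1C=C(CO[Si](c2ccccc2)(c2ccccc2)C(C)(C)C)CC[C@H]1C(C)C | intermediate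
16 | (2E)-3-[(1S,6S)-3-({[tert-butyl(diphenyl)silyl]oxy}methyl)-6-(propan-2-yl)cyclohex-2-en-1-yl]-2-(hydroxymethyl)prop-2-enal | O=C/C(CO)=C/[C@@H]1C=C(CO[Si](c2ccccc2)(c2ccccc2)C(C)(C)C)CC[C@H]1C(C)C | intermediate
17 | (2E)-2-({[tert-butyl(dimethyl)silyl]oxy}methyl)-3-[(1S,6S)-3-({[tert-butyl(diphenyl)silyl]oxy}methyl)-6-(propan-2-yl)cyclohex-2-en-1-yl]prop-2-enal | O=C/C(CO[Si](C)(C)C(C)(C)C)=C/[C@@H]1C=C(CO[Si](c2ccccc2)(c2ccccc2)C(C)(C)C)CC[C@H]1C(C)C | intermediate
18 | (2E)-2-({[tert-butyl(dimethyl)silyl]oxy}methyl)-3-[(1S,6S)-3-({[tert-butyl(diphenyl)silyl]oxy}methyl)-6-(propan-2-yl)cyclohex-2-en-1-yl]prop-2-enoic acid | OC(=O)/C(CO[Si](C)(C)C(C)(C)C)=C/[C@@H]1C=C(CO[Si](c2ccccc2)(c2ccccc2)C(C)(C)C)CC[C@H]1C(C)C | intermediate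
19 | (2R)-5-oxo-2-(propan-2-yl)hexanal | CC(C)[C@H](C=O)CCC(C)=O | intermediate
20 | aldol adduct: (4R)-3-hydroxy-4-(propan-2-yl)cyclohexan-1-one, both C3 epimers | CC(C)[C@H]1CCC(=O)CC1O | intermediate
21 | (4R)-4-(propan-2-yl)cyclohex-2-en-1-one ((R)-cryptone) | CC(C)[C@H]1CCC(=O)C=C1 | intermediate
22 | magnesium enolate: bromomagnesium (3S,4R)-3-[(2,2-dimethyl-1,3-dioxan-5-ylidene)methyl]-4-(propan-2-yl)cyclohex-1-en-1-olate | CC1(C)OCC(=C[C@H]2C=C(O[Mg]Br)CC[C@@H]2C(C)C)CO1 | intermediate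
23 | (3S,4R)-3-[(2,2-dimethyl-1,3-dioxan-5-ylidene)methyl]-4-(propan-2-yl)cyclohex-1-en-1-yl trifluoromethanesulfonate (3,4-trans) | CC1(C)OCC(=C[C@H]2C=C(OS(=O)(=O)C(F)(F)F)CC[C@@H]2C(C)C)CO1 | intermediate
24 | [(3R,4R)-3-[(2,2-dimethyl-1,3-dioxan-5-ylidene)methyl]-4-(propan-2-yl)cyclohex-1-en-1-yl]methanol | CC1(C)OCC(=C[C@H]2C=C(CO)CC[C@@H]2C(C)C)CO1 | intermediate
25 | tert-butyl {[(3R,4R)-3-[(2,2-dimethyl-1,3-dioxan-5-ylidene)methyl]-4-(propan-2-yl)cyclohex-1-en-1-yl]methyl} carbonate | CC1(C)OCC(=C[C@H]2C=C(COC(=O)OC(C)(C)C)CC[C@@H]2C(C)C)CO1 | intermediate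
26 | tert-butyl {[(3R,4R)-3-[3-hydroxy-2-(hydroxymethyl)prop-1-en-1-yl]-4-(propan-2-yl)cyclohex-1-en-1-yl]methyl} carbonate | OCC(CO)=C[C@H]1C=C(COC(=O)OC(C)(C)C)CC[C@@H]1C(C)C | intermediate
27 | (5aS,6R,9aS)-4-(hydroxymethyl)-9-methylidene-6-(propan-2-yl)-5a,6,7,8,9,9a-hexahydro-2-benzoxepin-1(3H)-one (trans ring fusion) | CC(C)[C@H]1CCC(=C)[C@H]2C(=O)OCC(CO)=C[C@H]12 | intermediate
28 | (5aS,6R,9aS)-9-methylidene-1-oxo-6-(propan-2-yl)-1,3,5a,6,7,8,9,9a-octahydro-2-benzoxepine-4-carbaldehyde | CC(C)[C@H]1CCC(=C)[C@H]2C(=O)OCC(C=O)=C[C@H]12 | intermediate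
29 | (5aS,6R,9S,9aS)-9-hydroxy-9-(hydroxymethyl)-1-oxo-6-(propan-2-yl)-1,3,5a,6,7,8,9,9a-octahydro-2-benzoxepine-4-carbaldehyde | CC(C)[C@H]1CC[C@@](O)(CO)[C@H]2C(=O)OCC(C=O)=C[C@H]12 | intermediate
30 | {(5aS,6R,9S,9aS)-4-formyl-9-hydroxy-1-oxo-6-(propan-2-yl)-1,3,5a,6,7,8,9,9a-octahydro-2-benzoxepin-9-yl}methyl (2E)-2-({[tert-butyl(dimethyl)silyl]oxy}methyl)-3-[(1S,6S)-3-({[tert-butyl(diphenyl)silyl]oxy}methyl)-6-(propan-2-yl)cyclohex-2-en-1-yl]prop-2-enoate | CC(C)[C@H]1CC[C@@](O)(COC(=O)/C(=C/[C@@H]2C=C(CO[Si](c3ccccc3)(c3ccccc3)C(C)(C)C)CC[C@H]2C(C)C)CO[Si](C)(C)C(C)(C)C)[C@H]2C(=O)OCC(C=O)=C[C@H]12 | intermediate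
31 | (5aS,6R,9S,9aS)-9-({[(2E)-2-({[tert-butyl(dimethyl)silyl]oxy}methyl)-3-[(1S,6S)-3-({[tert-butyl(diphenyl)silyl]oxy}methyl)-6-(propan-2-yl)cyclohex-2-en-1-yl]prop-2-enoyl]oxy}methyl)-9-hydroxy-1-oxo-6-(propan-2-yl)-1,3,5a,6,7,8,9,9a-octahydro-2-benzoxepine-4-carboxylic acid | CC(C)[C@H]1CC[C@@](O)(COC(=O)/C(=C/[C@@H]2C=C(CO[Si](c3ccccc3)(c3ccccc3)C(C)(C)C)CC[C@H]2C(C)C)CO[Si](C)(C)C(C)(C)C)[C@H]2C(=O)OCC(C(=O)O)=C[C@H]12 | intermediate
32 | (5aS,6R,9S,9aS)-9-hydroxy-9-({[(2E)-2-(hydroxymethyl)-3-[(1S,6S)-3-(hydroxymethyl)-6-(propan-2-yl)cyclohex-2-en-1-yl]prop-2-enoyl]oxy}methyl)-1-oxo-6-(propan-2-yl)-1,3,5a,6,7,8,9,9a-octahydro-2-benzoxepine-4-carboxylic acid (CNP0361406.8) | CC(C)[C@H]1CC[C@@](O)(COC(=O)/C(=C/[C@@H]2C=C(CO)CC[C@H]2C(C)C)CO)[C@H]2C(=O)OCC(C(=O)O)=C[C@H]12 | target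

## Step count

Total: 25 steps. Longest linear sequence: 14 steps (1, 2, 3, 6–13, 23–25; the branch through 1, 2, 3, 6, 16–22, 23–25 is equally long).

## Three steps most likely to fail

**Step 20 (the proposed new carbonylative lactonization).** Possible failures:
- carbonylation at the CH2 terminus, giving linear esters or oligomers;
- intramolecular O-allylation to a dihydropyran instead of CO uptake;
- the cis ring fusion at C9a;
- re-ionization of the product, which is itself an allylic ester.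

Fallback (known chemistry), setting out from 24 and returning at 27. Alcohol 24 is O-alkylated with Bu3SnCH2I (KH, THF) to the (tributylstannyl)methyl ether F1. n-BuLi at −78 °C triggers tin–lithium exchange and the Wittig–Still [2,3]-sigmatropic rearrangement, which forms the C–C bond at the ring carbon anti to the neighbouring side chain and gives the homoallylic alcohol F2 with the exocyclic methylene. Dess–Martin oxidation gives the aldehyde F3 and Pinnick oxidation the acid F4. Aqueous acetic acid removes the acetonide to give the dihydroxy acid F5. Shiina lactonization (2-methyl-6-nitrobenzoic anhydride, DMAP, high dilution) then closes the only ring that can form, through the (Z)-CH2OH, to 27.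

**Step 11 (E-selective mono-oxidation of the diol).** Possible failures: oxidation of the wrong CH2OH or over-oxidation to the dialdehyde.

Fallback, setting out from 15 and returning at 17. Lipase-catalysed acylation (lipase PS, vinyl acetate) acetylates the less hindered hydroxyl and gives the (E)-monoacetate F6. TBSCl/imidazole converts the other hydroxyl to the silyl ether acetate F7. K2CO3/MeOH removes the acetyl group to give the allylic alcohol F8. MnO2 then oxidizes the single free hydroxyl to 17.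

**Step 22 (dihydroxylation).** Possible failures: attack on the axial face, or the free primary hydroxyl of 29 opening the seven-membered lactone to the five-membered isomer before it is acylated.

Fallback, setting out from 28 and returning at 30, with 29 bypassed. A ketone-catalysed asymmetric epoxidation of the 1,1-disubstituted alkene (Shi-type chiral dioxirane, Oxone, buffered) gives the spiro-epoxide F9 with the oxygen equatorial. The cesium salt of acid 18 (Cs2CO3, DMF, 60 °C) then opens F9 at its CH2 carbon, so the primary oxygen arrives already acylated and the tertiary hydroxyl is released, giving 30.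

## Further compounds

F1 | step 20 | (tributylstannyl)methyl ether: tributyl({[(3R,4R)-3-[(2,2-dimethyl-1,3-dioxan-5-ylidene)methyl]-4-(propan-2-yl)cyclohex-1-en-1-yl]methoxy}methyl)stannane | CC1(C)OCC(=C[C@H]2C=C(COC[Sn](CCCC)(CCCC)CCCC)CC[C@@H]2C(C)C)CO1
F2 | step 20 | homoallylic alcohol: [(1S,5R,6S)-6-[(2,2-dimethyl-1,3-dioxan-5-ylidene)methyl]-2-methylidene-5-(propan-2-yl)cyclohexyl]methanol | CC(C)[C@H]1CCC(=C)[C@@H](CO)[C@@H]1C=C1COC(C)(C)OC1
F3 | step 20 | aldehyde: (1S,5R,6S)-6-[(2,2-dimethyl-1,3-dioxan-5-ylidene)methyl]-2-methylidene-5-(propan-2-yl)cyclohexane-1-carbaldehyde | CC(C)[C@H]1CCC(=C)[C@@H](C=O)[C@@H]1C=C1COC(C)(C)OC1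
F4 | step 20 | acid: (1S,5R,6S)-6-[(2,2-dimethyl-1,3-dioxan-5-ylidene)methyl]-2-methylidene-5-(propan-2-yl)cyclohexane-1-carboxylic acid | CC(C)[C@H]1CCC(=C)[C@@H](C(=O)O)[C@@H]1C=C1COC(C)(C)OC1
F5 | step 20 | dihydroxy acid: (1S,5R,6S)-6-[3-hydroxy-2-(hydroxymethyl)prop-1-en-1-yl]-2-methylidene-5-(propan-2-yl)cyclohexane-1-carboxylic acid | CC(C)[C@H]1CCC(=C)[C@@H](C(=O)O)[C@@H]1C=C(CO)CO
F6 | step 11 | (E)-monoacetate: (2E)-3-[(1S,6S)-3-({[tert-butyl(diphenyl)silyl]oxy}methyl)-6-(propan-2-yl)cyclohex-2-en-1-yl]-2-(hydroxymethyl)prop-2-en-1-yl acetate | CC(=O)OC/C(=C/[C@@H]1C=C(CO[Si](c2ccccc2)(c2ccccc2)C(C)(C)C)CC[C@H]1C(C)C)CO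
F7 | step 11 | silyl ether acetate: (2Z)-2-({[tert-butyl(dimethyl)silyl]oxy}methyl)-3-[(1S,6S)-3-({[tert-butyl(diphenyl)silyl]oxy}methyl)-6-(propan-2-yl)cyclohex-2-en-1-yl]prop-2-en-1-yl acetate | CC(=O)OC/C(=C/[C@@H]1C=C(CO[Si](c2ccccc2)(c2ccccc2)C(C)(C)C)CC[C@H]1C(C)C)CO[Si](C)(C)C(C)(C)C
F8 | step 11 | allylic alcohol: (2Z)-2-({[tert-butyl(dimethyl)silyl]oxy}methyl)-3-[(1S,6S)-3-({[tert-butyl(diphenyl)silyl]oxy}methyl)-6-(propan-2-yl)cyclohex-2-en-1-yl]prop-2-en-1-ol | OC/C(=C/[C@@H]1C=C(CO[Si](c2ccccc2)(c2ccccc2)C(C)(C)C)CC[C@H]1C(C)C)CO[Si](C)(C)C(C)(C)C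
F9 | step 22 | spiro-epoxide: (5aS,6R,9S,9aS)-1-oxo-6-(propan-2-yl)-3,5a,6,7,8,9a-hexahydro-1H-spiro[2-benzoxepine-9,2'-oxirane]-4-carbaldehyde | CC(C)[C@H]1CC[C@@]3(CO3)[C@H]2C(=O)OCC(C=O)=C[C@H]12
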